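The readings were computed with made-up constants; scatter was added.

Slowness comes first: after 6.00 h the ash run still holds 70% of its substrate, so each set-up comes down to how much substrate is lost and what that loss becomes.

| setting | ash | elm | larch | midnight | autumn | spring |
|---|---|---|---|---|---|---|
| substrate | 14 mM | 7 mM | 10 mM | 14 mM | 14 mM | 14 mM |
| remark | run made earlier | run made earlier | run made earlier | a single well-mixed tank run continuously and read at steady state, 6.0 h in it on average | everything together in a closed stirred flask, run for 6.0 h | one stirred flow tank at steady state, fed with the mixture as stated, mean residence time 30.0 h |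
| time |  |  |  |  | 6.0 h |  |

| run | time / h | target / % | substrate / % |
|---|---|---|---|
| ash | 0.333 | 1 | 98 |
| ash | 1.00 | 5 | 93 |
| ash | 1.50 | 6 | 92 |
| ash | 2.50 | 6 | 88 |
| ash | 4.00 | 11 | 79 |
| ash | 5.00 | 18 | 74 |
| ash | 6.00 | 19 | 70 |
| elm | 0.500 | 5 | 97 |
| elm | 0.667 | 3 | 95 |
| elm | 1.00 | 4 | 96 |
| elm | 1.50 | 6 | 91 |
| elm | 2.50 | 7 | 88 |
| elm | 4.00 | 12 | 83 |
| elm | 6.00 | 17 | 75 |
| larch | 0.833 | 3 | 93 |
| larch | 1.50 | 6 | 92 |
| larch | 2.50 | 8 | 89 |
| larch | 3.00 | 11 | 84 |
| larch | 4.00 | 11 | 81 |
| larch | 5.00 | 14 | 77 |
| larch | 6.00 | 17 | 72 |

(scatter of a reading: 1.5 percentage points)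

- the stated concentrations are those of everything mixed, before any reaction; amounts are the same in each set-up
- the earlier runs were made in a closed, stirred flask

* the set-up with the highest amount of target at the outlet or at the end, in percent of the substrate put in ("none" if the first two lie within 2 percentage points) (midnight / autumn / spring / none)
* amount of target at the outlet or at the end, in percent of the substrate put in, midnight
* amount of target at the outlet or at the end, in percent of the substrate put in, autumn
* amount of target at the outlet or at the end, in percent of the substrate put in, spring

At its last reading, ash shows 19% target on 30.0% of substrate lost. That gives 0.633 for the share of lost substrate standing as target, the overall selectivity. An even split, the zero of this scale, is 0.5. Elm at 7 mM reads 0.680 and larch at 10 mM reads 0.607.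

Two views part here. The forecast reads “This suggests a first-order route to target plus a roughly second-order side loss”. It gives 16% for midnight, 18.5% for autumn and 43% for spring (range 33% to 50%), on 42% substrate left in spring, and names spring as best.

A scatter of 1.5 percentage points on ash's target reading moves its share by 0.0500, and the three shares spread over 0.0729, less than two such moves, so I read no order with charge from them and hold the share fixed. Autumn repeats ash, at 19%. For midnight, ash's first-order rate of 0.0594 h⁻¹ in the tank balance gives 16.7%. For spring, elm's rate of 0.0479 h⁻¹ leaves 41.0%, which is 5.74 mM and below elm's own charge. My spring is then 37.4%, still the best set-up but lower than the forecast's.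

    substrate ⇌ isomer of the product (K = 5.68, k = 0.0105 h⁻¹)
    substrate ⇌ target (K = 1.91, k = 0.0367 h⁻¹)
    2 substrate → homo dimer (k = 0.404 M⁻¹ h⁻¹)

The flask gives 15.1%, 17.6% and 32.4%, with spring best, and the forecast's spring stands 11 points above it. Spring ends with 46.4% substrate and 13.9% isomer of the product. The fixed share on its lost 53.6% gives 33.9%, less than the forecast's 43%. The forecast's view keeps midnight and autumn, which fall inside its ranges. Autumn left for 60.0 h holds 43.6% target, less than the 63.3% that the share gives on the whole charge.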